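- It is impossible for a flask to couple more substrate than it holds coupling partner, at one partner per coupling, so I count turnovers.

common to all: left-handed substrate 0.56 M; right-handed substrate 0.56 M

|  | coupling partner | remark | time |
|---|---|---|---|
| north-east | 0.13 M | run made earlier |  |
| south-west | 2.2 M | run made earlier |  |
| teal | 0.600 M |  | 1.0 h |
| green | 0.200 M |  | 1.0 h |
| blue | 0.400 M |  | 1.0 h |
| ochre | 0.840 M |  | 1.0 h |
| grey | 3.00 M |  | 1.0 h |

- north-east (time / min: left-handed product / %, left-handed substrate / %): 4.00: 1.5, 48.3; 10.0: 4.6, 45.6; 20.0: 3.5, 43.4; 30.0: 4.2, 42.3; 40.0: 4.4, 43.1
- south-west (time / min: left-handed product / %, left-handed substrate / %): 8.00: 30.7, 17.1; 15.0: 39.1, 8.9; 25.0: 42.9, 2.0; 30.0: 43.3, 2.4; 40.0: 46.6, 0.2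

(scatter of a reading: 1 percentage point)

1. the flasks by amount of left-handed product, in percent of the left-handed substrate and right-handed substrate together charged, highest first, at 1.0 h (teal / green / blue / ochre / grey)
2. the amount of left-handed product, in percent of the left-handed substrate and right-handed substrate together charged of the flask you put first, at 1.0 h
3. the amount of left-handed product, in percent of the left-handed substrate and right-handed substrate together charged of the flask you put last, at 1.0 h

- coupling partner is single-handed; left-handed substrate and right-handed substrate are mirror images of each other, charged as a racemate, each of them at the stated concentration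
- the handed part of coupling partner does not stay in what it makes, so the products of the two hands are mirror images too

- [coupling partner] charged over [left-handed substrate] plus [right-handed substrate] charged, 2.68 in grey, is what I call the turnover ratio; below one the partner is the limiting reagent, above one the substrates are.
- In the north-east run, at ratio 0.116, left-handed substrate has lost 6.9 percentage points by the last reading, yet left-handed product reads 4.4%, less than that loss, so I take product to pass into its mirror image and give each hand an equal share.
- My ceiling for left-handed product, as a fraction of the combined substrate charge, is therefore the ratio divided by 2, stopping at 0.5: north-east allows 5.80%, and the south-west run, at ratio 1.96, reads 46.6% after 40.0 min.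
- I therefore rank the flasks by ratio, with green just under 8.93% and grey just under 0.5 of the combined charge.
- The forecast, holding that “each substrate couples once with the partner”, gives grey > ochre > teal > blue > green, with 46.5% and 7%.
- The simulation gives grey > ochre > teal > blue > green, with grey at 48.7% and green at 7.95%, both under their ceilings.

    coupling partner + left-handed substrate → left-handed product (k = 0.00122 /M/s)
    coupling partner ⇌ dormant form (K = 9.60, k = 1.18 × 10⁻⁴ /s)
    coupling partner + right-handed substrate → right-handed product (k = 6.51 × 10⁻⁴ /M/s)
    coupling partner → decomposition product (k = 5.61 × 10⁻⁷ /s)
    left-handed product ⇌ right-handed product (k = 5.23 × 10⁻⁴ /s)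

- Grey's ratio is 2.68; one more flask like grey, with 1.2 M of coupling partner, has ratio 1.07, again above one, so its ceiling is again 0.5 of the combined charge, but at 1.0 h it gives 37.5% of left-handed product, with 7.21% of left-handed substrate, 17.8% of right-handed substrate, 15% of the partner's charge free and 0.182 M of dormant form.

All runs stem from a simulated flask with constants of no real substance; the scatter is artificial.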